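In the delta run and in the flask, the two substrates and the two products add up to the charge at every moment, so the product readings also give the substrate left. Let the depth be ln(c(substrates charged) / c(substrates left)). If the two substrates together are pseudo-first-order, the partner stays near its charge and free catalyst dies first order, then the rate of depth gain divided by the rate of free catalyst loss is constant. Time drops out, with the charges of partner and substrates held fixed:

final depth = reach × c(free catalyst charged)

| flask | left-handed substrate | right-handed substrate | partner | free catalyst | remark | time |
|---|---|---|---|---|---|---|
| delta | 0.20 M | 0.20 M | 0.80 M | 0.40 mM | run made earlier |  |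
| flask | 0.20 M | 0.20 M | 0.800 M | 0.20 mM |  | 6.0 d |
delta run (percent of the left-handed substrate and right-handed substrate together charged)

| time / h | left-handed product / % | right-handed product / % |
|---|---|---|
| 3.00 | 11.8 | 5.5 |
| 5.00 | 13.6 | 7.6 |
| 8.00 | 19.6 | 10.8 |
| 12.0 | 23.1 | 13.5 |
| 20.0 | 28.3 | 15.9 |
| 30.0 | 32.8 | 20.2 |
| 40.0 | 34.7 | 21.0 |

(readings scatter by 1 percentage point)
1. left-handed product and right-handed product together, in percent of the left-handed substrate and right-handed substrate charged together, at 6.0 d
2. excess of left-handed product over right-handed product in the product at 6.0 d
3. whether the exchange between left-handed substrate and right-handed substrate keeps pace with the reaction: how far the product's excess at 6.0 d gets from its value without exchange to its value with instant exchange (above 80% keeps pace, below 20% hardly takes part, else lags behind)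
- free catalyst is single-handed; left-handed substrate and right-handed substrate are mirror images of each other, charged as a racemate, each of them at the stated concentration
- the numbers in the tables scatter with a standard deviation of 1 percentage point
- what may be going on: partner + free catalyst + left-handed substrate -> free catalyst + left-handed product; partner + free catalyst + right-handed substrate -> free catalyst + right-handed product; left-handed substrate <-> right-handed substrate; free catalyst -> spent catalyst A; partner + free catalyst -> spent catalyst B; partner <-> dormant form
- an excess is the difference of the two amounts in percent of their sum
- an excess is below zero if the other one leads
- no earlier run changes the charge of free catalyst; that part of a forecast is a guess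

Which inputs must be good? Take the time first. The delta run reads depth A = 0.583 at 20.0 h and depth B = 0.814 at 40.0 h, twice as late. Each such interval therefore shrinks the gain by a factor 0.396, which gives a time constant of 21.6 h. The flask's 6.0 d spans 6.67 of these, so the time needn't be known well. The partner and substrate charges equal the delta run's. The free catalyst charge differs: by the rule above depth follows it in proportion, and at 0.20 mM it is half the delta run's, a change no run tests. My reckoning from these readings, which carry their scatter:

final depth, delta run = A·A / (A + A − B) = 0.965

reach, the final depth per free catalyst charged = 2.41 mM⁻¹

flask: depth 0.483, so y = 38.3%

The forecast, higher than this on y, gave 40%, 29% and "hardly takes part", reading “kinetic resolution with no visible exchange”.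

The flask gives 39.6% and an excess of 28.6%, and the exchange lags behind: the excess gets 66% of the way from its 24.2% without exchange towards instant exchange. At 3.00 d the excess of right-handed over left-handed substrate stands at 0.279%.

    partner + free catalyst + left-handed substrate → free catalyst + left-handed product (k = 286 M⁻² h⁻¹)
    partner + free catalyst + right-handed substrate → free catalyst + right-handed product (k = 151 M⁻² h⁻¹)
    left-handed substrate ⇌ right-handed substrate (k = 0.0580 h⁻¹)
    free catalyst → spent catalyst A (k = 0.0439 h⁻¹)
    partner + free catalyst → spent catalyst B (k = 0.0131 M⁻¹ h⁻¹)
    partner ⇌ dormant form (K = 0.190, k = 0.139 h⁻¹)

The flask's own reach is 2.52 mM⁻¹. With 8.0 × 10⁻⁵ M of free catalyst and all else unchanged, the reach read from the delta run gives y = 17.6%; the computed flask gives 19.3%.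

The readings are simulated for substances that don't exist, noise included.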